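**Strategy.** The target is a 2-methoxy-1,4-benzoquinone whose ring carbon C6 carries the side chain (C1'H2–C2'H(OAc)–C3'…C13'). Everything rests on cutting the C6–C1' bond. In the quinone ring, C6 lies ortho to the C1 oxygen, whose other ortho carbon C2 bears OMe and whose para carbon C4 is oxygenated. At the arene oxidation level C6 is therefore the only hydrogen-bearing position to which an O1-allyl group can migrate for good. Heating allyl 2,4-dimethoxyphenyl ether thus forges C6–C1' regiospecifically in one operation and delivers C1'–C3' as an allyl handle. Its terminal alkene becomes a resolved (S)-epoxide, which a decyl nucleophile opens before acetylation and oxidative unveiling of the quinone.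

Key step: step 3

**Remarks on the chemistry**
- Locants: C1 is the quinone carbonyl flanked by C2 (OMe) and C6 (side chain), and C4 is the second carbonyl. The same ring locants are used for the arene precursors. The side chain is C1' (CH2), C2' (CH–OAc), C3'–C13'.
- C2' of the target is (R). The (S)-epoxide 10 has the same spatial arrangement; the descriptor changes on opening only because the former epoxide CH2 drops below CH2Ar in CIP rank. No inversion occurs anywhere.
- "salen" denotes the N,N'-bis(3,5-di-tert-butylsalicylidene)cyclohexane-1,2-diaminato ligand; (S,S)-(salen)Co(OAc) is its trivalent cobalt acetate complex.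
- Assumption: decylmagnesium bromide is taken as the commercial ether solution.
- Phenols 3 and 7 are electron-rich and air-sensitive; both should be handled under argon and carried on promptly.

**Route**

Step 1
Reactants: 1 2,4-dimethoxybenzaldehyde
Product: 3 2,4-dimethoxyphenol, via 2,4-dimethoxyphenyl formate 2 (not isolated)
Conditions: mCPBA (1.3 equiv), CH2Cl2, 0 °C → rt; aq NaHCO3/Na2S2O3 wash; then K2CO3 (0.1 equiv), MeOH, rt, Ar
Reagents that add atoms: mCPBA (3-chloroperoxybenzoic acid), OOC(=O)c1cccc(Cl)c1
Why: Baeyer–Villiger (Dakin-type) oxidation, in which the electron-rich aryl group migrates in preference to hydride in the Criegee adduct to give aryl formate 2, which base-catalysed methanolysis should cleave cleanly to phenol 3.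

Step 2
Reactants: 3 2,4-dimethoxyphenol; 4 allyl bromide
Product: 5 1-(allyloxy)-2,4-dimethoxybenzene
Conditions: K2CO3 (2 equiv), acetone, reflux, Ar
Reagents that add atoms: none
Why: Williamson ether synthesis, the phenoxide displacing bromide by SN2 under K2CO3/acetone conditions that favour O- over C-allylation.

Step 3
Reactants: 5 1-(allyloxy)-2,4-dimethoxybenzene
Product: 7 2-allyl-4,6-dimethoxyphenol, via 6-allyl-2,4-dimethoxycyclohexa-2,4-dien-1-one 6 (not isolated)
Conditions: degassed N,N-diethylaniline, 200 °C, sealed vessel, Ar; dilute HCl wash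
Reagents that add atoms: none
Why: On heating, the ether should undergo a concerted, suprafacial [3,3]-sigmatropic shift through a chair-like six-membered transition state in which the O1–CH2 bond breaks as the allyl terminus bonds to C6, giving dienone 6, whose C6–H then tautomerises to restore the aromatic ring as phenol 7. This is the classical aromatic Claisen rearrangement of an allyl aryl ether, which applies directly to this substrate class. No ring is closed, and the only sp3 centre created (C6 of 6) is erased on enolisation, so no stereocontrol is required. The selectivity needed is positional: migration to C2 would give a dienone with a quaternary OMe-bearing carbon that cannot enolise and can only return by the reverse shift, and onward Cope transfer to C4 is equally unproductive because C4 also carries OMe, so C6, the sole hydrogen-bearing ortho carbon, is the only irreversible exit. The basic, degassed medium is chosen to suppress acid-promoted cyclisation of the ortho-allylphenol to a dihydrobenzofuran and air oxidation of the product.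

Step 4
Reactants: 7 2-allyl-4,6-dimethoxyphenol
Product: 8 1-allyl-2,3,5-trimethoxybenzene
Conditions: MeI (1.5 equiv), K2CO3 (2 equiv), DMF, rt, Ar
Reagents that add atoms: iodomethane, CI
Why: Williamson O-methylation, which caps the phenol so that it can neither cyclise onto the later epoxide nor quench the Grignard reagent, and completes the C1/C4 dimethoxy pair needed for the final oxidative demethylation.

Step 5
Reactants: 8 1-allyl-2,3,5-trimethoxybenzene
Product: 9 rac-2-(2,3,5-trimethoxybenzyl)oxirane
Conditions: mCPBA (1.2 equiv), NaHCO3, CH2Cl2, 0 °C → rt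
Reagents that add atoms: mCPBA (3-chloroperoxybenzoic acid), OOC(=O)c1cccc(Cl)c1
Why: Prilezhaev epoxidation, a concerted oxygen transfer from the peracid to the isolated terminal alkene, with buffering and low temperature to hold back arene oxidation; the product is racemic by design.

Step 6
Reactants: 9 rac-2-(2,3,5-trimethoxybenzyl)oxirane
Product: 10 (S)-2-(2,3,5-trimethoxybenzyl)oxirane
Conditions: (S,S)-(salen)Co(OAc) (0.5–1 mol%), H2O (0.55 equiv), THF (minimal), 0 °C → rt; chromatography to remove the diol
Reagents that add atoms: none
Why: Jacobsen hydrolytic kinetic resolution, in which the (S,S)-configured trivalent cobalt salen catalyst is expected to hydrate the (R)-epoxide far faster than its antipode, so that C2' is set by catalyst control and the unreacted (S)-epoxide should be recovered in high enantiomeric purity once slightly more than half of 9 has been consumed.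

Step 7
Reactants: 10 (S)-2-(2,3,5-trimethoxybenzyl)oxirane; 11 decylmagnesium bromide
Product: 12 (R)-1-(2,3,5-trimethoxyphenyl)tridecan-2-ol
Conditions: 11 (1.5 equiv, 1.0 M in Et2O), CuI (10 mol%), THF, −30 → 0 °C; sat. aq NH4Cl
Reagents that add atoms: none
Why: Copper-catalysed Grignard opening of a terminal epoxide, the decyl cuprate attacking the unsubstituted C3' in SN2 fashion so that the C2'–O bond and its configuration are untouched.

Step 8
Reactants: 12 (R)-1-(2,3,5-trimethoxyphenyl)tridecan-2-ol
Product: 13 (R)-1-(2,3,5-trimethoxyphenyl)tridecan-2-yl acetate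
Conditions: Ac2O (1.5 equiv), pyridine, DMAP (5 mol%), CH2Cl2, rt
Reagents that add atoms: acetic anhydride, CC(=O)OC(C)=O
Why: DMAP-catalysed O-acylation through the N-acetylpyridinium ion, which acylates the secondary alcohol with retention because the C2'–O bond is never broken.

Step 9
Reactants: 13 (R)-1-(2,3,5-trimethoxyphenyl)tridecan-2-yl acetate
Product: 14 (R)-1-(5-methoxy-3,6-dioxocyclohexa-1,4-dien-1-yl)tridecan-2-yl acetate (the target, 2-[(R)-2-acetoxytridecyl]-6-methoxy-1,4-benzoquinone)
Conditions: (NH4)2Ce(NO3)6 (2.5 equiv), MeCN–H2O 2:1, 0 °C, 15–30 min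
Reagents that add atoms: water, O
Why: Oxidative demethylation with ceric ammonium nitrate (tetravalent cerium), in which two one-electron oxidations and water addition at the para-related C1 and C4 methoxy-bearing carbons release methanol and give the para-quinone, the C2 methoxy group remaining as a vinylogous ester and the acetate and stereocentre being inert under the brief, cold conditions.

**Compound list**

1 | 2,4-dimethoxybenzaldehyde | COc1ccc(C=O)c(OC)c1 | starting material
2 | 2,4-dimethoxyphenyl formate | COc1ccc(OC=O)c(OC)c1 | intermediate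
3 | 2,4-dimethoxyphenol | COc1ccc(O)c(OC)c1 | intermediate
4 | allyl bromide | C=CCBr | starting material
5 | 1-(allyloxy)-2,4-dimethoxybenzene | C=CCOc1ccc(OC)cc1OC | intermediate
6 | 6-allyl-2,4-dimethoxycyclohexa-2,4-dien-1-one (racemic, transient) | C=CCC1C=C(OC)C=C(OC)C1=O | intermediate
7 | 2-allyl-4,6-dimethoxyphenol | C=CCc1cc(OC)cc(OC)c1O | intermediate
8 | 1-allyl-2,3,5-trimethoxybenzene | C=CCc1cc(OC)cc(OC)c1OC | intermediate
9 | rac-2-(2,3,5-trimethoxybenzyl)oxirane | COc1cc(CC2CO2)c(OC)c(OC)c1 | intermediate
10 | (S)-2-(2,3,5-trimethoxybenzyl)oxirane | COc1cc(C[C@H]2CO2)c(OC)c(OC)c1 | intermediate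
11 | decylmagnesium bromide | CCCCCCCCCC[Mg]Br | starting material
12 | (R)-1-(2,3,5-trimethoxyphenyl)tridecan-2-ol | CCCCCCCCCCC[C@H](Cc1cc(OC)cc(OC)c1OC)O | intermediate
13 | (R)-1-(2,3,5-trimethoxyphenyl)tridecan-2-yl acetate | CCCCCCCCCCC[C@H](Cc1cc(OC)cc(OC)c1OC)OC(C)=O | intermediate
14 | (R)-1-(5-methoxy-3,6-dioxocyclohexa-1,4-dien-1-yl)tridecan-2-yl acetate | CCCCCCCCCCC[C@H](CC1=CC(=O)C=C(OC)C1=O)OC(C)=O | target

**Step count**

Total steps: 9. Longest linear sequence: 9 (1 → 14).

**Steps most likely to fail, with fallbacks**

Step 3 (Claisen rearrangement). At 200 °C the electron-rich phenol may be lost to air oxidation, to thermal degradation or to cyclisation of the ortho-allylphenol, or the rearrangement may stall. Fallback: setting out from 3, the C6–C1' bond would be made by chelation-controlled ortho-formylation instead (MgCl2, Et3N, paraformaldehyde, MeCN, reflux), which can only reach C6 and should give 2-hydroxy-3,5-dimethoxybenzaldehyde F1. O-Methylation (MeI, K2CO3, DMF) would give 2,3,5-trimethoxybenzaldehyde F2, and NaBH4 reduction in MeOH would give (2,3,5-trimethoxyphenyl)methanol F3. PBr3 in Et2O at 0 °C would then give 1-(bromomethyl)-2,3,5-trimethoxybenzene F4, and CuI-catalysed coupling of this benzylic bromide with vinylmagnesium bromide in THF rejoins the route at 8.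

Step 5 (epoxidation). Electrophilic oxidation of the trioxygenated ring by the peracid may outrun epoxidation of the unactivated terminal alkene. Fallback: setting out from 8, the alkene would be dihydroxylated with catalytic OsO4 and N-methylmorpholine N-oxide in acetone–water, an oxidant that leaves the arene alone, to give rac-3-(2,3,5-trimethoxyphenyl)propane-1,2-diol F5. Selective primary sulfonylation (TsCl, Et3N, catalytic Bu2SnO, CH2Cl2) would give rac-2-hydroxy-3-(2,3,5-trimethoxyphenyl)propyl 4-methylbenzenesulfonate F6, and ring closure with K2CO3 in MeOH returns to the route at 9.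

Step 9 (quinone formation). Demethylation may occur across the vicinal C1/C2 pair instead of the para C1/C4 pair, or the radical cation may dimerise, so positional selectivity and yield may erode. Fallback: setting out from 7, the C1 oxygen would be carried as a benzyl ether so that the quinone arises from a free para-methoxyphenol.
- Benzylation (BnBr, K2CO3, DMF) gives 1-allyl-2-(benzyloxy)-3,5-dimethoxybenzene F7.
- The operations of steps 5–8 are repeated: mCPBA gives rac-2-[2-(benzyloxy)-3,5-dimethoxybenzyl]oxirane F8; the same hydrolytic kinetic resolution gives (S)-2-[2-(benzyloxy)-3,5-dimethoxybenzyl]oxirane F9; decylmagnesium bromide/CuI gives (R)-1-[2-(benzyloxy)-3,5-dimethoxyphenyl]tridecan-2-ol F10; Ac2O/pyridine/DMAP gives (R)-1-[2-(benzyloxy)-3,5-dimethoxyphenyl]tridecan-2-yl acetate F11.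
- Hydrogenolysis (H2, Pd/C, EtOAc) frees the phenol, (R)-1-(2-hydroxy-3,5-dimethoxyphenyl)tridecan-2-yl acetate F12.
- Oxidation with PhI(OAc)2 in MeCN–H2O at 0 °C, which can only engage the C1 hydroxyl and the para C4 methoxy carbon, arrives at 14.

**Further compounds**

F1 | step 3 | 2-hydroxy-3,5-dimethoxybenzaldehyde | COc1cc(C=O)c(O)c(OC)c1
F2 | step 3 | 2,3,5-trimethoxybenzaldehyde | COc1cc(C=O)c(OC)c(OC)c1
F3 | step 3 | (2,3,5-trimethoxyphenyl)methanol | COc1cc(CO)c(OC)c(OC)c1
F4 | step 3 | 1-(bromomethyl)-2,3,5-trimethoxybenzene | COc1cc(CBr)c(OC)c(OC)c1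
F5 | step 5 | rac-3-(2,3,5-trimethoxyphenyl)propane-1,2-diol | COc1cc(CC(O)CO)c(OC)c(OC)c1
F6 | step 5 | rac-2-hydroxy-3-(2,3,5-trimethoxyphenyl)propyl 4-methylbenzenesulfonate | COc1cc(CC(O)COS(=O)(=O)c2ccc(C)cc2)c(OC)c(OC)c1
F7 | step 9 | 1-allyl-2-(benzyloxy)-3,5-dimethoxybenzene | C=CCc1cc(OC)cc(OC)c1OCc1ccccc1
F8 | step 9 | rac-2-[2-(benzyloxy)-3,5-dimethoxybenzyl]oxirane | COc1cc(CC2CO2)c(OCc2ccccc2)c(OC)c1
F9 | step 9 | (S)-2-[2-(benzyloxy)-3,5-dimethoxybenzyl]oxirane | COc1cc(C[C@H]2CO2)c(OCc2ccccc2)c(OC)c1
F10 | step 9 | (R)-1-[2-(benzyloxy)-3,5-dimethoxyphenyl]tridecan-2-ol | CCCCCCCCCCC[C@H](Cc1cc(OC)cc(OC)c1OCc1ccccc1)O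
F11 | step 9 | (R)-1-[2-(benzyloxy)-3,5-dimethoxyphenyl]tridecan-2-yl acetate | CCCCCCCCCCC[C@H](Cc1cc(OC)cc(OC)c1OCc1ccccc1)OC(C)=O
F12 | step 9 | (R)-1-(2-hydroxy-3,5-dimethoxyphenyl)tridecan-2-yl acetate | CCCCCCCCCCC[C@H](Cc1cc(OC)cc(OC)c1O)OC(C)=O
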